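**Retrosynthetic overview**

1. The target is epicatechin-(4β→8)-epicatechin-(4β→8)-epicatechin-(4β→8)-catechin. Its three C4–C8 bonds are cut first; each is made, from the lower end upwards, by 4β-selective Friedel–Crafts alkylation of the growing chain (begun with benzylated (+)-catechin) with one and the same 4-hydroxy epicatechin unit, made once and used three times.
2. Ring C of that unit is cut at C2–C3 and at O1–C8a. This leads back to a ring B aldehyde (C2 and O1) and a ring A allylboronate in which C3 is the benzyloxy-bearing γ-carbon, C4 the central sp2 carbon and C8a carries fluorine; the C4=CH2 left by the allyl transfer is then turned into C4–OH.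
3. Enabling feature: O1–C2(H)(aryl) is a benzaldehyde carbonyl in disguise; C3 bears oxygen next to benzylic C4, which must later become a cation and so may be sp2 now; and C8a of ring A is ortho to C4 and meta to the C5 and C7 oxygens, so it can hold fluoride and take the new alkoxide in a six-membered closure.
4. Stereochemistry: C2 and C3 of every epicatechin unit come from one catalytic event (chiral phosphoric acid; 2,3-cis from a reagent geometry fixed in the chelated enolate of an aryl ketone). Each C4 is relayed from C3 in the couplings. The catechin unit is bought.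
5. Ring order: rings A and B are bought benzenes; ring C of the epicatechin unit is closed in the key step (three copies of its product enter the target); ring C of catechin is bought.

Key step: step 6

Remark: the 4-hydroxy electrophile is drawn as the 3,4-cis alcohol expected from the reduction, but either C4 epimer serves because C4 becomes planar in the couplings; the (S)-configured phosphoric acid is chosen by analogy with the accepted sense of induction of this catalyst family and would be exchanged for its mirror image if the first run shows the opposite sense.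

**Route**

Step 1
Reactants: 1 1,3,5-trifluorobenzene
Product: 3 1,3-bis(benzyloxy)-5-fluorobenzene, via difluoro monoether 2 (not isolated)
Conditions: BnOH (2.1 equiv), NaH (2.1 equiv), THF, 0 °C; then 1, NMP, rt → 80 °C
Reagents that add atoms: benzyl alcohol, OCc1ccccc1
Why: Two successive SNAr displacements (addition–elimination through Meisenheimer intermediates) by sodium benzyloxide, each new benzyloxy group slowing the next displacement so that the reaction should stop at the bis-ether.

Step 2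
Reactants: 3 1,3-bis(benzyloxy)-5-fluorobenzene
Product: 4 1,5-bis(benzyloxy)-3-fluoro-2-iodobenzene
Conditions: NIS (1.0 equiv), TFA (cat.), MeCN, 0 °C → rt
Reagents that add atoms: N-iodosuccinimide, O=C1CCC(=O)N1I
Why: Electrophilic aromatic iodination, expected at the carbon para to one benzyloxy group, ortho to the other and flanked by the small fluorine, not at the more hindered carbon between the two benzyloxy groups, as in formylations of the dimethoxy analogue.

Step 3
Reactants: 4 1,5-bis(benzyloxy)-3-fluoro-2-iodobenzene; 5 2-(benzyloxy)-N-methoxy-N-methylacetamide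
Product: 7 2-(benzyloxy)-1-[2,4-bis(benzyloxy)-6-fluorophenyl]ethan-1-one, via arylmagnesium chloride 6 (not isolated)
Conditions: i-PrMgCl·LiCl, THF, −40 °C; then 5, −40 → 0 °C; aq. NH4Cl
Reagents that add atoms: none
Why: Iodine–magnesium exchange is fast at −40 °C, where the ortho-fluoro aryl Grignard reagent does not yet collapse to an aryne, and acylation of the N-methoxy-N-methylamide (Weinreb ketone synthesis) stops at the ketone through the chelated tetrahedral adduct.

Step 4
Reactants: 7 2-(benzyloxy)-1-[2,4-bis(benzyloxy)-6-fluorophenyl]ethan-1-one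
Product: 9 (Z)-2-(benzyloxy)-1-[2,4-bis(benzyloxy)-6-fluorophenyl]ethenyl trifluoromethanesulfonate, via sodium Z-enolate 8 (not isolated)
Conditions: NaN(SiMe3)2, THF, −78 °C; then PhNTf2, −78 → 0 °C
Reagents that add atoms: N-phenylbis(trifluoromethanesulfonimide), O=S(=O)(N(c1ccccc1)S(=O)(=O)C(F)(F)F)C(F)(F)F
Why: Deprotonation of the α-alkoxy ketone should give the sodium-chelated Z enolate (enolate oxygen cis to the benzyloxy group), which is O-sulfonylated with retention of that geometry (enol triflate formation).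

Step 5
Reactants: 9 (Z)-2-(benzyloxy)-1-[2,4-bis(benzyloxy)-6-fluorophenyl]ethenyl trifluoromethanesulfonate
Product: 10 2-{(E)-3-(benzyloxy)-2-[2,4-bis(benzyloxy)-6-fluorophenyl]prop-2-en-1-yl}-4,4,5,5-tetramethyl-1,3,2-dioxaborolane
Conditions: IZnCH2Bpin (from ICH2Bpin, Zn, THF), Pd(PPh3)4 (5 mol%), THF, 40 °C
Reagents that add atoms: 2-(iodomethyl)-4,4,5,5-tetramethyl-1,3,2-dioxaborolane (used as its iodozinc derivative), CC1(C)OB(CI)OC1(C)C
Why: Negishi coupling: oxidative addition of zerovalent palladium into the alkenyl C–OTf bond and transfer of the borylmethyl group from zinc go with retention of alkene geometry, so the CH2B carbon ends up cis to the benzyloxy group.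

Step 6
Reactants: 10 2-{(E)-3-(benzyloxy)-2-[2,4-bis(benzyloxy)-6-fluorophenyl]prop-2-en-1-yl}-4,4,5,5-tetramethyl-1,3,2-dioxaborolane; 11 3,4-bis(benzyloxy)benzaldehyde
Product: 14 (2R,3R)-3,5,7-tris(benzyloxy)-2-[3,4-bis(benzyloxy)phenyl]-4-methylidene-3,4-dihydro-2H-chromene, via pinacol borate 12 (not isolated), via potassium alkoxide 13 (not isolated)
Conditions: (S)-TRIP [(S)-3,3'-bis(2,4,6-triisopropylphenyl)-1,1'-binaphthyl-2,2'-diyl hydrogen phosphate] (5 mol%), 4 Å molecular sieves, toluene, −30 → 0 °C; then KOt-Bu (2.2 equiv), 18-crown-6, DMF, 0 → 70 °C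
Reagents that add atoms: none
Why: The phosphoric acid hydrogen-bonds to a boronate oxygen and the formyl hydrogen and so activates a closed six-membered chair transition state in which the γ-carbon of 10 (C3) attacks the aldehyde carbon (C2) while boron passes to the aldehyde oxygen (O1), giving borate 12; tert-butoxide then takes boron, and the freed potassium alkoxide 13 adds to C8a and expels fluoride through a Meisenheimer intermediate. The closest known reactions are the chiral phosphoric acid-catalysed syn-alkoxyallylboration of aryl aldehydes with γ-alkoxyallyl pinacolboronates of this geometry and the alkoxide SNAr on 3,5-dialkoxyfluorobenzenes used to make flavans, run here one after the other in the same flask. Ring C closes in the second event by 6-exo attack of O1 on the aromatic carbon C8a (addition–elimination); the first event closes no ring. C2 is set by the catalyst, which should expose the Si face of 11, and C3 follows from the chair, in which the benzyloxy group is axial because it is cis to the CH2B carbon, so that the 1,2-syn adduct and hence the 2,3-cis (2R,3R) chroman results. The step needs syn over anti selectivity, which rests on the geometric purity of 10, and closure through O1 alone, which is secured because O3 is a benzyl ether that can neither migrate nor cyclise to a dihydrobenzofuran. The exocyclic methylene stands in for the C4 carbonyl, so the new carbon–carbon bond cannot reopen and C3–H is not acidic, and the kinetic 2,3-cis relation should survive the basic ring closure.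

Step 7
Reactants: 14 (2R,3R)-3,5,7-tris(benzyloxy)-2-[3,4-bis(benzyloxy)phenyl]-4-methylidene-3,4-dihydro-2H-chromene
Product: 15 (2R,3S)-3,5,7-tris(benzyloxy)-2-[3,4-bis(benzyloxy)phenyl]-2,3-dihydro-4H-chromen-4-one
Conditions: OsO4 (2 mol%), NaIO4, 2,6-lutidine, dioxane–H2O, rt
Reagents that add atoms: sodium periodate (terminal oxidant, oxygen delivered through OsO4), [Na+].[O-]I(=O)(=O)=O
Why: Lemieux–Johnson oxidation: osmium-catalysed dihydroxylation of the only alkene and periodate cleavage of the diol give the ketone, the 2,6-lutidine buffer being too weak a base to epimerise C3.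

Step 8
Reactants: 15 (2R,3S)-3,5,7-tris(benzyloxy)-2-[3,4-bis(benzyloxy)phenyl]-2,3-dihydro-4H-chromen-4-one
Product: 16 (2R,3R,4R)-3,5,7-tris(benzyloxy)-2-[3,4-bis(benzyloxy)phenyl]-3,4-dihydro-2H-chromen-4-ol
Conditions: NaBH4, THF–MeOH, −20 → 0 °C
Reagents that add atoms: none
Why: Borohydride reduction of the aryl ketone; hydride is expected to enter anti to the axial C3 benzyloxy group to give mainly the 3,4-cis alcohol, and the C4 configuration is in any case erased in the next step.

Step 9
Reactants: 17 (+)-catechin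
Product: 18 5,7,3',4'-tetra-O-benzyl-(+)-catechin
Conditions: BnBr (4.4 equiv), K2CO3, DMF, 0 °C → rt
Reagents that add atoms: benzyl bromide, BrCc1ccccc1
Why: Williamson etherification under carbonate base alkylates the four phenols selectively, the secondary C3 alcohol being too weakly acidic to react.

Step 10
Reactants: 16 (2R,3R,4R)-3,5,7-tris(benzyloxy)-2-[3,4-bis(benzyloxy)phenyl]-3,4-dihydro-2H-chromen-4-ol; 18 5,7,3',4'-tetra-O-benzyl-(+)-catechin
Product: 19 [3,5,7,3',4'-penta-O-benzylepicatechin]-(4β→8)-[5,7,3',4'-tetra-O-benzylcatechin]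
Conditions: 18 (4 equiv), BF3·OEt2 (0.3 equiv), CH2Cl2, −78 → −30 °C
Reagents that add atoms: none
Why: Lewis acid ionisation of the benzylic C4–OH gives a flavan-4-yl cation stabilised by the C5 and C7 oxygens, which alkylates C8 of 18 (Friedel–Crafts alkylation) from the face opposite the cis C2 aryl and C3 benzyloxy groups, setting the new C4 as 4β (3,4-trans).

Step 11
Reactants: 16 (2R,3R,4R)-3,5,7-tris(benzyloxy)-2-[3,4-bis(benzyloxy)phenyl]-3,4-dihydro-2H-chromen-4-ol; 19 the protected dimer
Product: 20 [3,5,7,3',4'-penta-O-benzylepicatechin]-(4β→8)-[3,5,7,3',4'-penta-O-benzylepicatechin]-(4β→8)-[5,7,3',4'-tetra-O-benzylcatechin]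
Conditions: 19 (3 equiv), BF3·OEt2 (0.3 equiv), CH2Cl2, −78 → −30 °C
Reagents that add atoms: none
Why: The same Friedel–Crafts alkylation, expected at the free and least hindered C8 of the upper unit of 19, with the new C4 again set trans to the C3 benzyloxy group (4β) by attack anti to the C2 and C3 substituents.

Step 12
Reactants: 16 (2R,3R,4R)-3,5,7-tris(benzyloxy)-2-[3,4-bis(benzyloxy)phenyl]-3,4-dihydro-2H-chromen-4-ol; 20 the protected trimer
Product: 21 [3,5,7,3',4'-penta-O-benzylepicatechin]-(4β→8)-[3,5,7,3',4'-penta-O-benzylepicatechin]-(4β→8)-[3,5,7,3',4'-penta-O-benzylepicatechin]-(4β→8)-[5,7,3',4'-tetra-O-benzylcatechin]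
Conditions: 20 (3 equiv), BF3·OEt2 (0.3 equiv), CH2Cl2, −78 → −30 °C
Reagents that add atoms: none
Why: A third Friedel–Crafts alkylation of the same kind at C8 of the top unit of 20, the 4β configuration again following from attack anti to the cis C2 aryl and C3 benzyloxy groups of the cation.

Step 13
Reactants: 21 the nonadeca-O-benzyl tetramer
Product: 22 epicatechin-(4β→8)-epicatechin-(4β→8)-epicatechin-(4β→8)-catechin (the target)
Conditions: H2 (1 atm), Pd(OH)2/C, THF–MeOH–H2O, rt
Reagents that add atoms: none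
Why: Hydrogenolysis cleaves the sixteen aryl benzyl ethers and the three secondary benzyl ethers to toluene without touching the interflavan C–C bonds or any stereocenter.

**Compound list**

1 | 1,3,5-trifluorobenzene | Fc1cc(F)cc(F)c1 | starting material
2 | 1-(benzyloxy)-3,5-difluorobenzene | Fc1cc(F)cc(OCc2ccccc2)c1 | intermediate
3 | 1,3-bis(benzyloxy)-5-fluorobenzene | Fc1cc(OCc2ccccc2)cc(OCc2ccccc2)c1 | intermediate
4 | 1,5-bis(benzyloxy)-3-fluoro-2-iodobenzene | Fc1cc(OCc2ccccc2)cc(OCc2ccccc2)c1I | intermediate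
5 | 2-(benzyloxy)-N-methoxy-N-methylacetamide | CON(C)C(=O)COCc1ccccc1 | starting material
6 | [2,4-bis(benzyloxy)-6-fluorophenyl]magnesium chloride | Cl[Mg]c1c(F)cc(OCc2ccccc2)cc1OCc1ccccc1 | intermediate
7 | 2-(benzyloxy)-1-[2,4-bis(benzyloxy)-6-fluorophenyl]ethan-1-one | O=C(COCc1ccccc1)c1c(F)cc(OCc2ccccc2)cc1OCc1ccccc1 | intermediate
8 | sodium (Z)-2-(benzyloxy)-1-[2,4-bis(benzyloxy)-6-fluorophenyl]ethen-1-olate | [Na+].[O-]/C(=C\OCc1ccccc1)c1c(F)cc(OCc2ccccc2)cc1OCc1ccccc1 | intermediate
9 | (Z)-2-(benzyloxy)-1-[2,4-bis(benzyloxy)-6-fluorophenyl]ethenyl trifluoromethanesulfonate | O=S(=O)(O/C(=C\OCc1ccccc1)c1c(F)cc(OCc2ccccc2)cc1OCc1ccccc1)C(F)(F)F | intermediate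
10 | 2-{(E)-3-(benzyloxy)-2-[2,4-bis(benzyloxy)-6-fluorophenyl]prop-2-en-1-yl}-4,4,5,5-tetramethyl-1,3,2-dioxaborolane | CC1(C)OB(C/C(=C\OCc2ccccc2)c2c(F)cc(OCc3ccccc3)cc2OCc2ccccc2)OC1(C)C | intermediate
11 | 3,4-bis(benzyloxy)benzaldehyde | O=Cc1ccc(OCc2ccccc2)c(OCc2ccccc2)c1 | starting material
12 | 2-{[(1R,2R)-2-(benzyloxy)-1-[3,4-bis(benzyloxy)phenyl]-3-[2,4-bis(benzyloxy)-6-fluorophenyl]but-3-en-1-yl]oxy}-4,4,5,5-tetramethyl-1,3,2-dioxaborolane | CC1(C)OB(O[C@H](c2ccc(OCc3ccccc3)c(OCc3ccccc3)c2)[C@H](OCc2ccccc2)C(=C)c2c(F)cc(OCc3ccccc3)cc2OCc2ccccc2)OC1(C)C | intermediate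
13 | potassium (1R,2R)-2-(benzyloxy)-1-[3,4-bis(benzyloxy)phenyl]-3-[2,4-bis(benzyloxy)-6-fluorophenyl]but-3-en-1-olate | [K+].[O-][C@H](c1ccc(OCc2ccccc2)c(OCc2ccccc2)c1)[C@H](OCc1ccccc1)C(=C)c1c(F)cc(OCc2ccccc2)cc1OCc1ccccc1 | intermediate
14 | (2R,3R)-3,5,7-tris(benzyloxy)-2-[3,4-bis(benzyloxy)phenyl]-4-methylidene-3,4-dihydro-2H-chromene | C(c1ccccc1)Oc1cc(OCc2ccccc2)c2c(c1)O[C@H](c1ccc(OCc3ccccc3)c(OCc3ccccc3)c1)[C@H](OCc1ccccc1)C2=C | intermediate
15 | (2R,3S)-3,5,7-tris(benzyloxy)-2-[3,4-bis(benzyloxy)phenyl]-2,3-dihydro-4H-chromen-4-one | C(c1ccccc1)Oc1cc(OCc2ccccc2)c2c(c1)O[C@H](c1ccc(OCc3ccccc3)c(OCc3ccccc3)c1)[C@H](OCc1ccccc1)C2=O | intermediate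
16 | (2R,3R,4R)-3,5,7-tris(benzyloxy)-2-[3,4-bis(benzyloxy)phenyl]-3,4-dihydro-2H-chromen-4-ol | C(c1ccccc1)Oc1cc(OCc2ccccc2)c2c(c1)O[C@H](c1ccc(OCc3ccccc3)c(OCc3ccccc3)c1)[C@H](OCc1ccccc1)[C@@H]2O | intermediate
17 | (+)-catechin | Oc1cc(O)c2c(c1)O[C@H](c1ccc(O)c(O)c1)[C@@H](O)C2 | starting material
18 | 5,7,3',4'-tetra-O-benzyl-(+)-catechin | C(c1ccccc1)Oc1cc(OCc2ccccc2)c2c(c1)O[C@H](c1ccc(OCc3ccccc3)c(OCc3ccccc3)c1)[C@@H](O)C2 | intermediate
19 | [3,5,7,3',4'-penta-O-benzylepicatechin]-(4β→8)-[5,7,3',4'-tetra-O-benzylcatechin] | C(c1ccccc1)Oc1cc(OCc2ccccc2)c2c(c1)O[C@H](c1ccc(OCc3ccccc3)c(OCc3ccccc3)c1)[C@H](OCc1ccccc1)[C@H]2c1c(OCc3ccccc3)cc(OCc3ccccc3)c2c1O[C@H](c1ccc(OCc3ccccc3)c(OCc3ccccc3)c1)[C@@H](O)C2 | intermediate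
20 | [3,5,7,3',4'-penta-O-benzylepicatechin]-(4β→8)-[3,5,7,3',4'-penta-O-benzylepicatechin]-(4β→8)-[5,7,3',4'-tetra-O-benzylcatechin] | C(c1ccccc1)Oc1cc(OCc2ccccc2)c2c(c1)O[C@H](c1ccc(OCc3ccccc3)c(OCc3ccccc3)c1)[C@H](OCc1ccccc1)[C@H]2c1c(OCc3ccccc3)cc(OCc3ccccc3)c2c1O[C@H](c1ccc(OCc3ccccc3)c(OCc3ccccc3)c1)[C@H](OCc1ccccc1)[C@H]2c1c(OCc3ccccc3)cc(OCc3ccccc3)c2c1O[C@H](c1ccc(OCc3ccccc3)c(OCc3ccccc3)c1)[C@@H](O)C2 | intermediate
21 | [3,5,7,3',4'-penta-O-benzylepicatechin]-(4β→8)-[3,5,7,3',4'-penta-O-benzylepicatechin]-(4β→8)-[3,5,7,3',4'-penta-O-benzylepicatechin]-(4β→8)-[5,7,3',4'-tetra-O-benzylcatechin] (nonadeca-O-benzyl tetramer, catechin C3–OH free) | C(c1ccccc1)Oc1cc(OCc2ccccc2)c2c(c1)O[C@H](c1ccc(OCc3ccccc3)c(OCc3ccccc3)c1)[C@H](OCc1ccccc1)[C@H]2c1c(OCc3ccccc3)cc(OCc3ccccc3)c2c1O[C@H](c1ccc(OCc3ccccc3)c(OCc3ccccc3)c1)[C@H](OCc1ccccc1)[C@H]2c1c(OCc3ccccc3)cc(OCc3ccccc3)c2c1O[C@H](c1ccc(OCc3ccccc3)c(OCc3ccccc3)c1)[C@H](OCc1ccccc1)[C@H]2c1c(OCc3ccccc3)cc(OCc3ccccc3)c2c1O[C@H](c1ccc(OCc3ccccc3)c(OCc3ccccc3)c1)[C@@H](O)C2 | intermediate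
22 | epicatechin-(4β→8)-epicatechin-(4β→8)-epicatechin-(4β→8)-catechin | Oc1cc(O)c2c(c1)O[C@H](c1ccc(O)c(O)c1)[C@H](O)[C@H]2c1c(O)cc(O)c2c1O[C@H](c1ccc(O)c(O)c1)[C@H](O)[C@H]2c1c(O)cc(O)c2c1O[C@H](c1ccc(O)c(O)c1)[C@H](O)[C@H]2c1c(O)cc(O)c2c1O[C@H](c1ccc(O)c(O)c1)[C@@H](O)C2 | target

**Step count and risks**

Total: 13 steps. Longest linear sequence: 12 steps (steps 1 to 8 and 10 to 13).

Steps most likely to fail:

Step 6. The allyl transfer from the hindered, β-aryl-substituted boronate may show too little facial or syn/anti discrimination, or the fluoride displacement may be slow enough for retro-allylation of the potassium alkoxide or migration of the exocyclic double bond into the ring to compete. The fallback sets out from 7 and 11 and keeps the ketone oxygen. Enolisation of 7 with an isopinocampheyl boron triflate (Ipc2BOTf, i-Pr2NEt; the pinene enantiomer chosen for the (1R) carbinol) should give the Z enol borinate, which adds to 11 in a syn-selective boron aldol reaction. Reduction of the boron aldolate in the same flask with LiBH4, before any free aldolate can undergo retro-aldol cleavage or epimerisation, should give the (1R,2S,3S)-diol F1. KOt-Bu in DMF then closes ring C by the same SNAr to give the C4-epimeric alcohol F2. F2 ionises to the same cation as 16 and takes its place in steps 10 to 12, so the route is rejoined at 19.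

Step 5. The cross-coupling of the electron-rich, doubly ortho-substituted enol triflate with the borylmethylzinc reagent may stall, or the allylboronate may be lost by protodeboronation under the coupling conditions. The fallback sets out from 9 and makes the carbon–boron bond first. Miyaura borylation of 9 (B2pin2, PdCl2(PPh3)2, PPh3, KOPh, toluene, 50 °C) should give the alkenylboronate F3 with retention of geometry. Matteson homologation (ICH2Cl, n-BuLi, THF, −78 °C → rt) then inserts the CH2 group between boron and carbon with retention, which returns to the route at 10.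

Step 12. With the valuable trimer used in limited excess, self-condensation of the electrophile, alkylation at C6 positions and over-extension of the product chain may erode the coupling. The fallback sets out from 16 and caps the electrophile. Bromination with NBS (CH2Cl2, −78 °C) should give the 8-bromo alcohol F4, which can no longer act as a nucleophile. Coupling of F4 with 20 in equimolar amounts (BF3·OEt2, CH2Cl2, −78 → −30 °C) should give the 8-bromo tetramer F5, whose top unit cannot be extended further. Hydrogenolysis (H2, Pd(OH)2/C, Et3N, THF–MeOH–H2O) removes bromine together with the benzyl groups and returns to the route at 22.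

Further compounds
F1 | step 6 | (1R,2S,3S)-2-(benzyloxy)-1-[3,4-bis(benzyloxy)phenyl]-3-[2,4-bis(benzyloxy)-6-fluorophenyl]propane-1,3-diol | O[C@H](c1ccc(OCc2ccccc2)c(OCc2ccccc2)c1)[C@H](OCc1ccccc1)[C@@H](O)c1c(F)cc(OCc2ccccc2)cc1OCc1ccccc1
F2 | step 6 | (2R,3R,4S)-3,5,7-tris(benzyloxy)-2-[3,4-bis(benzyloxy)phenyl]-3,4-dihydro-2H-chromen-4-ol | C(c1ccccc1)Oc1cc(OCc2ccccc2)c2c(c1)O[C@H](c1ccc(OCc3ccccc3)c(OCc3ccccc3)c1)[C@H](OCc1ccccc1)[C@H]2O
F3 | step 5 | 2-{(E)-2-(benzyloxy)-1-[2,4-bis(benzyloxy)-6-fluorophenyl]ethenyl}-4,4,5,5-tetramethyl-1,3,2-dioxaborolane | CC1(C)OB(/C(=C\OCc2ccccc2)c2c(F)cc(OCc3ccccc3)cc2OCc2ccccc2)OC1(C)C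
F4 | step 12 | (2R,3R,4R)-8-bromo-3,5,7-tris(benzyloxy)-2-[3,4-bis(benzyloxy)phenyl]-3,4-dihydro-2H-chromen-4-ol | C(c1ccccc1)Oc1cc(OCc2ccccc2)c2c(c1Br)O[C@H](c1ccc(OCc3ccccc3)c(OCc3ccccc3)c1)[C@H](OCc1ccccc1)[C@@H]2O
F5 | step 12 | [8-bromo-3,5,7,3',4'-penta-O-benzylepicatechin]-(4β→8)-[3,5,7,3',4'-penta-O-benzylepicatechin]-(4β→8)-[3,5,7,3',4'-penta-O-benzylepicatechin]-(4β→8)-[5,7,3',4'-tetra-O-benzylcatechin] | C(c1ccccc1)Oc1cc(OCc2ccccc2)c2c(c1Br)O[C@H](c1ccc(OCc3ccccc3)c(OCc3ccccc3)c1)[C@H](OCc1ccccc1)[C@H]2c1c(OCc3ccccc3)cc(OCc3ccccc3)c2c1O[C@H](c1ccc(OCc3ccccc3)c(OCc3ccccc3)c1)[C@H](OCc1ccccc1)[C@H]2c1c(OCc3ccccc3)cc(OCc3ccccc3)c2c1O[C@H](c1ccc(OCc3ccccc3)c(OCc3ccccc3)c1)[C@H](OCc1ccccc1)[C@H]2c1c(OCc3ccccc3)cc(OCc3ccccc3)c2c1O[C@H](c1ccc(OCc3ccccc3)c(OCc3ccccc3)c1)[C@@H](O)C2
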